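**Retrosynthetic overview**
1. Dihydropyran last: acid dehydration of a δ-hydroxy ketone, made by titanocene-mediated reductive opening of a spiro-epoxide and Giese addition to ethyl vinyl ketone (sets C6); the epoxide comes from the bridged amino ketone.
2. Piperidine ring by intramolecular Mannich closure on a tricyclic β,γ-unsaturated ketone (creates quaternary C19).
3. Seven-membered ring by nickel-catalysed intramolecular alkenyl triflate/alkyl chloride reductive coupling (C11–C12).
4. Ring B (cyclopentane) by a one-pot Mukaiyama–Michael/palladium-catalysed enolate alkenylation that joins a West bromo enol triflate (from cyclopentenone, asymmetric Mukaiyama–Michael) with an East amino vinyl ketone (from α-methylene-γ-butyrolactone).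
5. Ring order: cyclopentene (ring A, bought) → cyclopentane (ring B) → cycloheptene → piperidine → dihydropyran.

Atom labels: skeletal atoms are labelled in the order they stand in the target SMILES (C1–C7, O8, C9–C20, N21, C22; ester group and N-methyl carbon unlabelled). Ring A = C12–C16, ring B = C13/C14/C17/C18/C19.
Assumption: C9 (racemic in the East fragment) and C19 are left uncontrolled up to compound 19, because both are α to the C6 ketone and converge in step 13; the target is taken as the enantiomer drawn.

**West fragment**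

Step 1
Reactants: 1 methyl acetate
Product: 2 tert-butyl[(1-methoxyethenyl)oxy]dimethylsilane
Conditions: LDA, THF, −78 °C; TBSCl, DMPU, −78 °C to rt
Reagents that add atoms: tert-butyldimethylsilyl chloride (TBSCl), CC(C)(C)[Si](C)(C)Cl
Why: Kinetic ester enolisation and O-silylation (silyl ketene acetal formation) is a standard preparation of Mukaiyama donors; no stereocentre is formed.

Step 2
Reactants: 2 tert-butyl[(1-methoxyethenyl)oxy]dimethylsilane; 3 cyclopent-2-en-1-one
Product: 4 methyl 2-[(1R)-3-{[tert-butyl(dimethyl)silyl]oxy}cyclopent-2-en-1-yl]acetate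
Conditions: chiral imidodiphosphorimidate (IDPi) acid precatalyst (2 mol %), toluene, −60 °C
Reagents that add atoms: none
Why: Catalytic asymmetric Mukaiyama–Michael addition with silyl transfer: the silylated enone is paired with the confined chiral anion, which shields one face so that C14 is set as R, and the silyl group ends on oxygen, which fixes the enol ether at C12=C13.

Step 3
Reactants: 4 methyl 2-[(1R)-3-{[tert-butyl(dimethyl)silyl]oxy}cyclopent-2-en-1-yl]acetate
Product: 5 methyl 2-[(1R,2R)-2-bromo-3-oxocyclopentyl]acetate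
Conditions: NBS, NaHCO3, THF, −78 to 0 °C
Reagents that add atoms: N-bromosuccinimide, O=C1CCC(=O)N1Br
Why: Electrophilic α-bromination of a silyl enol ether occurs only at the enol carbon C13, so bromine is placed regiospecifically between the carbonyl and C14 (trans to the side chain; this centre becomes sp2 again in step 4).

Step 4
Reactants: 5 methyl 2-[(1R,2R)-2-bromo-3-oxocyclopentyl]acetate
Product: 6 methyl 2-[(1R)-2-bromo-3-{[(trifluoromethyl)sulfonyl]oxy}cyclopent-2-en-1-yl]acetate
Conditions: Tf2O, 2,6-di-tert-butyl-4-methylpyridine, CH2Cl2, −78 °C to rt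
Reagents that add atoms: trifluoromethanesulfonic anhydride, O=S(=O)(OS(=O)(=O)C(F)(F)F)C(F)(F)F
Why: Enol triflate formation: the hydrogen on the bromine-bearing C13 is the more acidic α-hydrogen of the O-triflylated ketone, so enolisation goes toward C13 and gives the tetrasubstituted 2-bromo enol triflate with two differentiated alkenyl electrophiles; C14 is untouched.

Step 5
Reactants: 6 methyl 2-[(1R)-2-bromo-3-{[(trifluoromethyl)sulfonyl]oxy}cyclopent-2-en-1-yl]acetate
Product: 7 tert-butyl{[(1E)-2-[(1R)-2-bromo-3-{[(trifluoromethyl)sulfonyl]oxy}cyclopent-2-en-1-yl]-1-methoxyethenyl]oxy}dimethylsilane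
Conditions: LDA, THF, −78 °C; TBSCl, DMPU, −78 to −20 °C
Reagents that add atoms: tert-butyldimethylsilyl chloride (TBSCl), CC(C)(C)[Si](C)(C)Cl
Why: Kinetic ester enolisation and O-silylation (Ireland conditions) give the isolable (E)-silyl ketene acetal; the alkenyl bromide and triflate are inert at −78 °C and C14 carries no acidic hydrogen.

**East fragment**

Step 6
Reactants: 8 3-methylideneoxolan-2-one (α-methylene-γ-butyrolactone); 9 methylamine
Product: 10 3-[(methylamino)methyl]oxolan-2-one (racemic)
Conditions: MeNH2 (2 M in THF, 3 equiv), 0 °C, 1 h; evaporation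
Reagents that add atoms: none
Why: Aza-Michael addition of the amine to the exocyclic acrylate is fast at 0 °C and outpaces lactone aminolysis; the new centre (later C9) is racemic and stays epimerisable.

Step 7
Reactants: 10 3-[(methylamino)methyl]oxolan-2-one
Product: 11 tert-butyl N-methyl-N-[(2-oxooxolan-3-yl)methyl]carbamate
Conditions: Boc2O, Et3N (cat.), CH2Cl2, 0 °C to rt
Reagents that add atoms: di-tert-butyl dicarbonate, CC(C)(C)OC(=O)OC(=O)OC(C)(C)C
Why: N-acylation (carbamate protection) removes the nucleophilic, basic N–H before the organometallic steps.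

Step 8
Reactants: 11 tert-butyl N-methyl-N-[(2-oxooxolan-3-yl)methyl]carbamate
Product: 12 tert-butyl N-{4-hydroxy-2-[methoxy(methyl)carbamoyl]butyl}-N-methylcarbamate
Conditions: MeNH(OMe)·HCl, i-PrMgCl, THF, −20 to 0 °C
Reagents that add atoms: N,O-dimethylhydroxylamine hydrochloride, CNOC.Cl
Why: Lactone aminolysis by the magnesium amide (Weinreb amide formation) opens the ring and frees the primary alcohol.

Step 9
Reactants: 12 tert-butyl N-{4-hydroxy-2-[methoxy(methyl)carbamoyl]butyl}-N-methylcarbamate
Product: 13 tert-butyl N-{4-chloro-2-[methoxy(methyl)carbamoyl]butyl}-N-methylcarbamate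
Conditions: PPh3, NCS, CH2Cl2, 0 °C to rt
Reagents that add atoms: N-chlorosuccinimide, O=C1CCC(=O)N1Cl
Why: Appel-type chlorination (SN2 on the alkoxyphosphonium salt) gives the primary chloride, chosen as the later sp3 electrophile because it is inert to enolates and to palladium.

Step 10
Reactants: 13 tert-butyl N-{4-chloro-2-[methoxy(methyl)carbamoyl]butyl}-N-methylcarbamate
Product: 14 tert-butyl N-[2-(2-chloroethyl)-3-oxopent-4-en-1-yl]-N-methylcarbamate
Conditions: vinylmagnesium bromide, THF, −78 to −20 °C; cold aq. HCl quench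
Reagents that add atoms: vinylmagnesium bromide, C=C[Mg]Br
Why: Weinreb ketone synthesis: the chelated tetrahedral magnesium adduct survives until the cold acidic quench, so one vinyl group is added and the vinyl ketone is released without conjugate addition.

**Union and endgame**

Step 11
Reactants: 7 tert-butyl{[(1E)-2-[(1R)-2-bromo-3-{[(trifluoromethyl)sulfonyl]oxy}cyclopent-2-en-1-yl]-1-methoxyethenyl]oxy}dimethylsilane; 14 tert-butyl N-[2-(2-chloroethyl)-3-oxopent-4-en-1-yl]-N-methylcarbamate
Product: 16 methyl (1R,6aR)-3-[2-({(tert-butoxycarbonyl)(methyl)amino}methyl)-4-chlorobutanoyl]-4-{[(trifluoromethyl)sulfonyl]oxy}-1,2,3,5,6,6a-hexahydropentalene-1-carboxylate, via TBS enol ether 15 (not isolated)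
Conditions: TBSNTf2 (5 mol %), CH2Cl2, −78 °C; solvent switch; Pd2(dba)3 (3 mol %), P(t-Bu)3 (7 mol %), Bu3SnF (1.5 equiv), CsF (0.2 equiv), toluene, 80 °C
Reagents that add atoms: none
Why: Proposed new method: a one-pot Mukaiyama–Michael/enolate alkenylation [3+2] annulation in which silyl-transfer conjugate addition of 7 to 14 forms C17–C18 and gives the regiodefined enol ether 15 (the enone approaches the ketene acetal anti to the bulky bromo-alkenyl carbon C13 in the allylic-strain-minimised conformer, placing H17 cis to H14), fluoride transfer from Bu3SnF then gives a tin enolate that is captured by the alkenylpalladium formed by selective oxidative addition of zerovalent palladium/P(t-Bu)3 into C13–Br (C12–OTf is spared in a non-polar solvent), and reductive elimination from the six-membered palladacycle closes ring B at C13–C19; the closest known chemistry is palladium-catalysed α-alkenylation/arylation of silyl enol ethers through tin or zinc enolates and tandem conjugate addition–enolate arylation.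

Step 12
Reactants: 16 methyl (1R,6aR)-3-[2-({(tert-butoxycarbonyl)(methyl)amino}methyl)-4-chlorobutanoyl]-4-{[(trifluoromethyl)sulfonyl]oxy}-1,2,3,5,6,6a-hexahydropentalene-1-carboxylate
Product: 17 tricyclic keto ester (5-5-7 cyclopent[cd]azulene-type skeleton; C6 ketone; C12=C13; CO2Me on C17; CH2N(Me)Boc on C9; 14R,17R; C9/C19 epimers)
Conditions: NiBr2(dme) (10 mol %), 4,4′-di-tert-butyl-2,2′-bipyridine (12 mol %), NaI (0.5 equiv), Mn powder (3 equiv), DMA, 60 °C, 0.01 M
Reagents that add atoms: none
Why: Nickel-catalysed intramolecular reductive cross-electrophile coupling: oxidative addition of zerovalent nickel into the alkenyl triflate C12–OTf, capture of the primary radical from C11–Cl (through the iodide formed in situ) and reductive elimination forge C11–C12 and close the seven-membered ring; no stereocentre is formed and ketone, ester and carbamate tolerate these neutral conditions.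

Step 13
Reactants: 17 tricyclic keto ester
Product: 20 bridged amino ketone (8-methyl-8-azabicyclo[4.3.1]decan-10-one core fused to rings A and B; 9R,14R,17R,19S), via amine 18 (not isolated), via iminium ion 19 (not isolated)
Conditions: TFA, CH2Cl2, 0 °C to rt; evaporation; aq. CH2O (37 %), AcOH, 60 °C
Reagents that add atoms: formaldehyde, C=O
Why: Boc cleavage then intramolecular Mannich reaction (piperidone-forming 6-endo closure): the N-methyleneiminium ion can only reach the dienol carbon C19, which it attacks on the face anti to the C17 ester and C15 (convex face of the diquinane), creating quaternary C19 with C20 cis to H14, while C9 equilibrates through the enol to the epimer that allows bridging.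

Step 14
Reactants: 20 bridged amino ketone
Product: 21 spiro-epoxide (oxirane on C6; either C6 epimer)
Conditions: Me3S+ I−, NaH, DMSO/THF, −10 to 0 °C (1.3 equiv ylide)
Reagents that add atoms: trimethylsulfonium iodide, C[S+](C)C.[I-]
Why: Corey–Chaykovsky epoxidation: the bridging ketone has no enolisable α-hydrogen (C19 quaternary, C9 bridgehead), so only carbonyl addition occurs, and the spiro configuration is irrelevant because C6 becomes a planar radical in step 15.

Step 15
Reactants: 21 spiro-epoxide; 22 pent-1-en-3-one (ethyl vinyl ketone)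
Product: 25 CNP0159589.3 (target; 6R,9S,14R,17R,19R), via hydroxy ketone 23 (not isolated), via hemiketal 24 (not isolated)
Conditions: Cp2TiCl2 (20 mol %), Mn powder (3 equiv), 2,4,6-collidine·HCl (3 equiv), 22 (5 equiv), THF, rt; filtration; CSA (1.5 equiv), 4 Å MS, benzene, 60 °C
Reagents that add atoms: none
Why: Titanocene-catalysed reductive epoxide opening (trivalent titanium, Nugent–RajanBabu type) gives the tertiary β-titanoxy radical at C6, which undergoes Giese addition to the enone on the face of the nitrogen bridge, away from the four-carbon bridge and ring B, setting C6 (R); the δ-hydroxy ketone closes to the hemiketal and acid-catalysed dehydration gives the endocyclic enol ether.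

**Compound list**
1 | methyl acetate | COC(C)=O | starting material
2 | tert-butyl[(1-methoxyethenyl)oxy]dimethylsilane | COC(=C)O[Si](C)(C)C(C)(C)C | intermediate
3 | cyclopent-2-en-1-one | O=C1C=CCC1 | starting material
4 | methyl 2-[(1R)-3-{[tert-butyl(dimethyl)silyl]oxy}cyclopent-2-en-1-yl]acetate | COC(=O)C[C@@H]1C=C(O[Si](C)(C)C(C)(C)C)CC1 | intermediate
5 | methyl 2-[(1R,2R)-2-bromo-3-oxocyclopentyl]acetate | COC(=O)C[C@@H]1[C@@H](Br)C(=O)CC1 | intermediate
6 | methyl 2-[(1R)-2-bromo-3-{[(trifluoromethyl)sulfonyl]oxy}cyclopent-2-en-1-yl]acetate | COC(=O)C[C@@H]1C(Br)=C(OS(=O)(=O)C(F)(F)F)CC1 | intermediate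
7 | (E)-TBS ketene acetal of 6 | CO/C(=C\[C@@H]1C(Br)=C(OS(=O)(=O)C(F)(F)F)CC1)O[Si](C)(C)C(C)(C)C | intermediate
8 | 3-methylideneoxolan-2-one | C=C1CCOC1=O | starting material
9 | methylamine | CN | starting material
10 | 3-[(methylamino)methyl]oxolan-2-one (racemic) | CNCC1CCOC1=O | intermediate
11 | tert-butyl N-methyl-N-[(2-oxooxolan-3-yl)methyl]carbamate (racemic) | CN(CC1CCOC1=O)C(=O)OC(C)(C)C | intermediate
12 | tert-butyl N-{4-hydroxy-2-[methoxy(methyl)carbamoyl]butyl}-N-methylcarbamate (racemic) | CON(C)C(=O)C(CCO)CN(C)C(=O)OC(C)(C)C | intermediate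
13 | tert-butyl N-{4-chloro-2-[methoxy(methyl)carbamoyl]butyl}-N-methylcarbamate (racemic) | CON(C)C(=O)C(CCCl)CN(C)C(=O)OC(C)(C)C | intermediate
14 | tert-butyl N-[2-(2-chloroethyl)-3-oxopent-4-en-1-yl]-N-methylcarbamate (racemic) | C=CC(=O)C(CCCl)CN(C)C(=O)OC(C)(C)C | intermediate
15 | methyl (2R)-2-[(1R)-2-bromo-3-(triflyloxy)cyclopent-2-en-1-yl]-5-(TBS-oxy)-6-({Boc(methyl)amino}methyl)-8-chlorooct-4-enoate (C9 epimers) | COC(=O)[C@H](CC=C(O[Si](C)(C)C(C)(C)C)C(CCCl)CN(C)C(=O)OC(C)(C)C)[C@@H]1C(Br)=C(OS(=O)(=O)C(F)(F)F)CC1 | intermediate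
16 | methyl (1R,6aR)-3-[2-({Boc(methyl)amino}methyl)-4-chlorobutanoyl]-4-(triflyloxy)-1,2,3,5,6,6a-hexahydropentalene-1-carboxylate (C9/C19 epimers) | COC(=O)[C@@H]1CC(C(=O)C(CCCl)CN(C)C(=O)OC(C)(C)C)C2=C(OS(=O)(=O)C(F)(F)F)CC[C@H]12 | intermediate
17 | tricyclic keto ester with CH2N(Me)Boc on C9 (14R,17R; C9/C19 epimers) | COC(=O)[C@@H]1CC2C(=O)C(CN(C)C(=O)OC(C)(C)C)CCC3=C2[C@@H]1CC3 | intermediate
18 | secondary amine from Boc cleavage of 17 | COC(=O)[C@@H]1CC2C(=O)C(CNC)CCC3=C2[C@@H]1CC3 | intermediate
19 | N-methyl-N-methyleneiminium ion of 18 | COC(=O)[C@@H]1CC2C(=O)C(C[N+](C)=C)CCC3=C2[C@@H]1CC3 | intermediate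
20 | bridged amino ketone (9R,14R,17R,19S) | O=C1[C@@H]2CCC3=C4[C@H](CC3)[C@H](C(=O)OC)C[C@@]41CN(C)C2 | intermediate
21 | spiro-epoxide on C6 (C6 unassigned) | C1OC12[C@@H]3CCC4=C5[C@H](CC4)[C@H](C(=O)OC)C[C@@]52CN(C)C3 | intermediate
22 | pent-1-en-3-one | CCC(=O)C=C | starting material
23 | δ-hydroxy ketone (C6 bears CH2OH and CH2CH2C(O)Et; 6R,9S,14R,17R,19R) | CCC(=O)CC[C@@]2(CO)[C@@H]1CCC3=C4[C@H](CC3)[C@H](C(=O)OC)C[C@@]42CN(C)C1 | intermediate
24 | cyclic hemiketal of 23 | CCC1(O)CC[C@@]2(CO1)[C@@H]1CCC3=C4[C@H](CC3)[C@H](C(=O)OC)C[C@@]42CN(C)C1 | intermediate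
25 | CNP0159589.3 | CCC1=CC[C@@]2(CO1)[C@@H]1CCC3=C4[C@H](CC3)[C@H](C(=O)OC)C[C@@]42CN(C)C1 | target

**Totals and risks**
Total step count: 15. Longest linear sequence: 10 steps (steps 1–5 then 11–15 from methyl acetate; equally steps 6–10 then 11–15).

Most likely to fail, step 11 (the proposed annulation): palladium may also insert into C12–OTf, or 15 may be protodesilylated before coupling. The fallback uses known chemistry and sets out from 15, now isolated after the Mukaiyama–Michael stage alone. Ring B is closed by a tin-hydride 5-exo-trig cyclisation of the alkenyl radical from C13–Br onto the enol ether (Bu3SnH, AIBN, benzene, 80 °C), giving the silyl ether F1. HF·pyridine gives the alcohol F2, and Dess–Martin oxidation comes back to the route at 16.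

Second, step 12: a seven-membered reductive cyclisation with a primary chloride may give reduction or dimers. The fallback sets out from 16. NaI in acetone gives the iodide F3, zinc insertion (Zn dust, LiCl, THF) gives the alkylzinc iodide F4, and an intramolecular Negishi coupling (Pd(OAc)2, SPhos, THF, 50 °C, high dilution) comes back at 17.

Third, step 15: the hindered C6 radical may be reduced or eliminate instead of adding, and its facial selectivity is the least secure stereochemical point. The fallback is polar and sets out from 20. Wittig methoxymethylenation (Ph3P=CHOMe from the phosphonium chloride and KHMDS) gives the enol ether F5, and aqueous HCl gives the aldehyde F6. DBU-mediated Michael addition of its enol to 22 gives the keto aldehyde F7. NaBH(OAc)3 reduces only the aldehyde and comes back at 23, which is dehydrated to 25 as in step 15.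

**Further compounds**
F1 | step 11 | TBS ether of the ring-B-closed secondary alcohol (C6–H, C6–OTBS) | COC(=O)[C@@H]1CC(C(O[Si](C)(C)C(C)(C)C)C(CCCl)CN(C)C(=O)OC(C)(C)C)C2=C(OS(=O)(=O)C(F)(F)F)CC[C@H]12
F2 | step 11 | secondary alcohol at C6 | COC(=O)[C@@H]1CC(C(O)C(CCCl)CN(C)C(=O)OC(C)(C)C)C2=C(OS(=O)(=O)C(F)(F)F)CC[C@H]12
F3 | step 12 | primary iodide analogue of 16 | COC(=O)[C@@H]1CC(C(=O)C(CCI)CN(C)C(=O)OC(C)(C)C)C2=C(OS(=O)(=O)C(F)(F)F)CC[C@H]12
F4 | step 12 | alkylzinc iodide from F3 | COC(=O)[C@@H]1CC(C(=O)C(CC[Zn]I)CN(C)C(=O)OC(C)(C)C)C2=C(OS(=O)(=O)C(F)(F)F)CC[C@H]12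
F5 | step 15 | methyl enol ether (C6=CH–OMe) from 20 | COC=C1[C@@H]2CCC3=C4[C@H](CC3)[C@H](C(=O)OC)C[C@@]41CN(C)C2
F6 | step 15 | aldehyde (C6–H, C6–CHO) | O=CC1[C@@H]2CCC3=C4[C@H](CC3)[C@H](C(=O)OC)C[C@@]41CN(C)C2
F7 | step 15 | keto aldehyde (C6 bears CHO and CH2CH2C(O)Et) | CCC(=O)CC[C@@]2(C=O)[C@@H]1CCC3=C4[C@H](CC3)[C@H](C(=O)OC)C[C@@]42CN(C)C1
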